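**Strategy.** Everything rests on disconnecting C3–C4 of the lower pyran ring (ring C of the flavan-3,4-diol unit). Because C3 carries oxygen and C4 is benzylic on ring A, C3 is brought in as the carbonyl carbon of a benzyl ester and C4 as an ortho-vinyl carbon. A Cp2Ti=CH2-mediated (Tebbe-type) olefinic-ester cyclisation joins them, closing ring C as a flat 3-benzyloxy-flav-3-ene in one operation. Its precursor is an (R)-α-aryloxy arylacetate hung on O1 of a vinylphenol that already bears the upper flavan. C2, set by Mitsunobu inversion of a catalytically made mandelate, then relays C3 and C4 in a single hydroboration. The same annulation first builds the upper unit.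

Key step: step 14

Remark on the chemistry: flavonoid numbering is used for both units (O1, C2, C3, C4, C4a to C8a; ring A the fused arene, ring B the 2-aryl group, ring C the pyran); β means the face opposite the C2 aryl group. Each 7,8-diol is carried as a diphenylmethylene ketal and every other hydroxyl as a benzyl ether, so one hydrogenolysis frees everything.

Step 1
Reactants: 1 pyrogallol
Product: 2 2,2-diphenyl-1,3-benzodioxol-4-ol
Conditions: Ph2CCl2 (1.1 equiv), neat, 160 °C, N2 sweep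
Reagents that add atoms: dichlorodiphenylmethane ClC(Cl)(c1ccccc1)c1ccccc1
Why: Diphenylmethylene ketal formation by double substitution on the gem-dichloride ties up one vicinal pair of hydroxyls (either pair gives the same product by symmetry) and leaves one phenol free as the future O1.

Step 2
Reactants: 2 2,2-diphenyl-1,3-benzodioxol-4-ol
Product: 3 5-bromo-2,2-diphenyl-1,3-benzodioxol-4-ol
Conditions: NBS (1.0 equiv), iPr2NH (10 mol %), CH2Cl2, −78 → 0 °C
Reagents that add atoms: N-bromosuccinimide O=C1CCC(=O)N1Br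
Why: Amine-mediated ortho-bromination of a phenol (hydrogen-bond delivery of the N-bromoamine) should brominate C5, ortho to the hydroxyl and para to a ring oxygen, giving a bromine that blocks this site in step 9 and is the handle for the vinyl group.

Step 3
Reactants: 3 5-bromo-2,2-diphenyl-1,3-benzodioxol-4-ol, 4 potassium vinyltrifluoroborate (CH2=CHBF3K)
Product: 5 2,2-diphenyl-5-vinyl-1,3-benzodioxol-4-ol
Conditions: Pd(OAc)2 (3 mol %), SPhos (6 mol %), K2CO3, 1,4-dioxane/H2O, 80 °C
Reagents that add atoms: none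
Why: Suzuki–Miyaura vinylation of the aryl bromide tolerates the free phenol and gives the ortho-vinylphenol whose vinyl CH becomes C4 of the upper unit.

Step 4
Reactants: 6 1-(benzyloxy)-4-bromobenzene, 7 dibenzyl oxalate
Product: 9 benzyl 2-[4-(benzyloxy)phenyl]-2-oxoacetate, via aryl Grignard reagent 8 (not isolated)
Conditions: Mg, THF, 40 °C; then added to 7 (1.5 equiv), THF, −78 °C; aq NH4Cl
Reagents that add atoms: none
Why: Mono-acylation of an aryl Grignard reagent by excess oxalate diester at low temperature stops at the α-keto ester, which already holds the benzyl ester that later becomes the 3-O-benzyl group.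

Step 5
Reactants: 9 benzyl 2-[4-(benzyloxy)phenyl]-2-oxoacetate
Product: 10 benzyl (2S)-2-[4-(benzyloxy)phenyl]-2-hydroxyacetate
Conditions: RuCl[(R,R)-TsDPEN](p-cymene) (1 mol %), HCO2H/Et3N (5:2), DMF, 25 °C
Reagents that add atoms: none
Why: Noyori-type asymmetric transfer hydrogenation of the aryl α-keto ester sets the one catalytically made stereocentre; the (R,R) ligand is chosen for the S alcohol by the usual aryl-ketone model, and the mirror-image complex is used should the sense prove opposite.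

Step 6
Reactants: 5 2,2-diphenyl-5-vinyl-1,3-benzodioxol-4-ol, 10 benzyl (2S)-2-[4-(benzyloxy)phenyl]-2-hydroxyacetate
Product: 11 benzyl (2R)-2-[4-(benzyloxy)phenyl]-2-[(2,2-diphenyl-5-vinyl-1,3-benzodioxol-4-yl)oxy]acetate
Conditions: PPh3, DIAD, toluene, 0 → 25 °C
Reagents that add atoms: none
Why: Mitsunobu etherification of the phenol with the secondary α-hydroxy ester proceeds by SN2 inversion (the ester suppresses ionisation), turning S into the R configuration needed at C2.

Step 7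
Reactants: 11 benzyl (2R)-2-[4-(benzyloxy)phenyl]-2-[(2,2-diphenyl-5-vinyl-1,3-benzodioxol-4-yl)oxy]acetate
Product: 12 (2R)-3-(benzyloxy)-2-[4-(benzyloxy)phenyl]-7,8-(diphenylmethylenedioxy)-2H-chromene
Conditions: Cp2Ti(μ-Cl)(μ-CH2)AlMe2 (Tebbe reagent, 4 equiv), pyridine (cat.), THF, 0 → 25 °C, then 65 °C, dark
Reagents that add atoms: none
Why: Tandem Tebbe methylenation/ring-closing olefin metathesis of the olefinic ester forms C3=C4 of the upper ring C as a benzyl enol ether without enolising the acidic C2–H, and rehearses step 14.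

Step 8
Reactants: 12 (2R)-3-(benzyloxy)-2-[4-(benzyloxy)phenyl]-7,8-(diphenylmethylenedioxy)-2H-chromene
Product: 14 (2R,3R,4S)-3-(benzyloxy)-2-[4-(benzyloxy)phenyl]-7,8-(diphenylmethylenedioxy)chroman-4-ol, via C4β borane adduct 13 (not isolated)
Conditions: BH3·THF (1.5 equiv), THF, 0 °C; then 3 M NaOH, 30 % H2O2, 0 → 25 °C
Reagents that add atoms: hydrogen peroxide OO
Why: Brown hydroboration–oxidation should place boron on C4 (β to the enol-ether oxygen) and hydrogen on C3 by syn addition to the face opposite the pseudoaxial C2 aryl group, so the 3-benzyloxy group ends cis to the aryl group and the 4-hydroxyl (retention on oxidation) trans to it.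

Step 9
Reactants: 14 (2R,3R,4S)-3-(benzyloxy)-2-[4-(benzyloxy)phenyl]-7,8-(diphenylmethylenedioxy)chroman-4-ol, 3 5-bromo-2,2-diphenyl-1,3-benzodioxol-4-ol
Product: 15 5-bromo-7-{(2R,3R)-3-(benzyloxy)-2-[4-(benzyloxy)phenyl]-7,8-(diphenylmethylenedioxy)chroman-4β-yl}-2,2-diphenyl-1,3-benzodioxol-4-ol
Conditions: 3 (4 equiv), BF3·OEt2 (1.2 equiv), CH2Cl2, −78 → −20 °C
Reagents that add atoms: none
Why: Lewis-acid ionisation of the 4-hydroxyl gives a benzylic cation stabilised by O1 and the para 7-oxygen; Friedel–Crafts capture by the phenol at its only activated free carbon (para to OH, the ortho site being blocked by bromine) occurs on the face opposite the C2 aryl and C3 benzyloxy groups and sets the 3,4-trans (4β) interflavan bond.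

Step 10
Reactants: 15 5-bromo-7-{(2R,3R)-3-(benzyloxy)-2-[4-(benzyloxy)phenyl]-7,8-(diphenylmethylenedioxy)chroman-4β-yl}-2,2-diphenyl-1,3-benzodioxol-4-ol, 4 potassium vinyltrifluoroborate (CH2=CHBF3K)
Product: 16 7-{(2R,3R)-3-(benzyloxy)-2-[4-(benzyloxy)phenyl]-7,8-(diphenylmethylenedioxy)chroman-4β-yl}-2,2-diphenyl-5-vinyl-1,3-benzodioxol-4-ol
Conditions: Pd(OAc)2 (5 mol %), SPhos (10 mol %), K2CO3, 1,4-dioxane/H2O, 80 °C
Reagents that add atoms: none
Why: The Suzuki–Miyaura vinylation of step 3 turns the blocking bromine into the vinyl group that supplies C4 of the lower unit.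

Step 11
Reactants: 17 1,2-bis(benzyloxy)-4-bromobenzene, 7 dibenzyl oxalate
Product: 19 benzyl 2-[3,4-bis(benzyloxy)phenyl]-2-oxoacetate, via aryl Grignard reagent 18 (not isolated)
Conditions: Mg, THF, 40 °C; then added to 7 (1.5 equiv), THF, −78 °C; aq NH4Cl
Reagents that add atoms: none
Why: The Grignard mono-acylation of oxalate used in step 4 gives the α-keto ester carrying ring B of the lower unit.

Step 12
Reactants: 19 benzyl 2-[3,4-bis(benzyloxy)phenyl]-2-oxoacetate
Product: 20 benzyl (2S)-2-[3,4-bis(benzyloxy)phenyl]-2-hydroxyacetate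
Conditions: RuCl[(R,R)-TsDPEN](p-cymene) (1 mol %), HCO2H/Et3N (5:2), DMF, 25 °C
Reagents that add atoms: none
Why: Noyori-type asymmetric transfer hydrogenation as in step 5 sets the S carbinol by catalyst control.

Step 13
Reactants: 16 7-{(2R,3R)-3-(benzyloxy)-2-[4-(benzyloxy)phenyl]-7,8-(diphenylmethylenedioxy)chroman-4β-yl}-2,2-diphenyl-5-vinyl-1,3-benzodioxol-4-ol, 20 benzyl (2S)-2-[3,4-bis(benzyloxy)phenyl]-2-hydroxyacetate
Product: 21 benzyl (2R)-2-[3,4-bis(benzyloxy)phenyl]-2-[(7-{(2R,3R)-3-(benzyloxy)-2-[4-(benzyloxy)phenyl]-7,8-(diphenylmethylenedioxy)chroman-4β-yl}-2,2-diphenyl-5-vinyl-1,3-benzodioxol-4-yl)oxy]acetate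
Conditions: PPh3, DIAD, toluene, 0 → 25 °C
Reagents that add atoms: none
Why: Mitsunobu etherification with SN2 inversion at the mandelate carbinol installs the O1–C2 bond of the lower unit with the R configuration.

Step 14
Reactants: 21 benzyl (2R)-2-[3,4-bis(benzyloxy)phenyl]-2-[(7-{(2R,3R)-3-(benzyloxy)-2-[4-(benzyloxy)phenyl]-7,8-(diphenylmethylenedioxy)chroman-4β-yl}-2,2-diphenyl-5-vinyl-1,3-benzodioxol-4-yl)oxy]acetate
Product: 22 (2R)-3-(benzyloxy)-2-[3,4-bis(benzyloxy)phenyl]-6-{(2R,3R)-3-(benzyloxy)-2-[4-(benzyloxy)phenyl]-7,8-(diphenylmethylenedioxy)chroman-4β-yl}-7,8-(diphenylmethylenedioxy)-2H-chromene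
Conditions: Cp2Ti(μ-Cl)(μ-CH2)AlMe2 (Tebbe reagent, 4 equiv), pyridine (cat.), THF (0.01 M), 0 → 25 °C, then 65 °C, dark
Reagents that add atoms: none
Why: Cp2Ti=CH2 released from the reagent first methylenates the benzyl ester carbonyl (C3) to the benzyl enol ether; on warming, the titanium carbene exchanges with the ortho-vinyl group to a titanium benzylidene at C4, which closes onto the enol ether by [2+2] cycloaddition and cycloreversion, expelling ethylene overall and forming C3=C4. The closest known reaction type is the tandem Tebbe methylenation/ring-closing olefin metathesis of olefinic esters to cyclic enol ethers. The one ring closed is the six-membered pyran ring C of the lower unit, by ring-closing metathesis through a titanacyclobutane between two sp2 termini held ortho to each other across O1 and C2. No stereocentre is created: C2 passes through unchanged because the reagent is Lewis acidic but not basic, and the flat enol ether it delivers is what lets C2 relay C3 and C4 in step 15. The step needs chemoselectivity for the single ester carbonyl and the single terminal alkene, secured because every other oxygen is an ether or ketal and every other unsaturation is aromatic, and ring closure over dimerisation, secured by the ortho tether and high dilution.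

Step 15
Reactants: 22 (2R)-3-(benzyloxy)-2-[3,4-bis(benzyloxy)phenyl]-6-{(2R,3R)-3-(benzyloxy)-2-[4-(benzyloxy)phenyl]-7,8-(diphenylmethylenedioxy)chroman-4β-yl}-7,8-(diphenylmethylenedioxy)-2H-chromene
Product: 24 (2R,3R,4S)-3-(benzyloxy)-2-[3,4-bis(benzyloxy)phenyl]-6-{(2R,3R)-3-(benzyloxy)-2-[4-(benzyloxy)phenyl]-7,8-(diphenylmethylenedioxy)chroman-4β-yl}-7,8-(diphenylmethylenedioxy)chroman-4-ol, via lower-unit C4β borane adduct 23 (not isolated)
Conditions: BH3·THF (1.5 equiv), THF, 0 °C; then 3 M NaOH, 30 % H2O2, 0 → 25 °C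
Reagents that add atoms: hydrogen peroxide OO
Why: Brown hydroboration–oxidation should put boron on C4 (β to the enol-ether oxygen) and hydrogen on C3 by syn addition to the face opposite the pseudoaxial C2 aryl group, so C2 sets C3 (OBn cis to the aryl group) and C4 (OH trans to OBn, retention on oxidation) in one event, giving the 2,3-cis-3,4-trans array.

Step 16
Reactants: 24 (2R,3R,4S)-3-(benzyloxy)-2-[3,4-bis(benzyloxy)phenyl]-6-{(2R,3R)-3-(benzyloxy)-2-[4-(benzyloxy)phenyl]-7,8-(diphenylmethylenedioxy)chroman-4β-yl}-7,8-(diphenylmethylenedioxy)chroman-4-ol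
Product: 25 (2R,3R,4S)-2-(3,4-dihydroxyphenyl)-6-[(2R,3R,4S)-3,7,8-trihydroxy-2-(4-hydroxyphenyl)chroman-4-yl]chroman-3,4,7,8-tetrol
Conditions: H2 (1 atm), Pd(OH)2/C, THF/EtOAc/H2O, 25 °C; filtration under argon, lyophilisation
Reagents that add atoms: none
Why: Catalytic hydrogenolysis cleaves the five benzyl ethers and both diphenylmethylene ketals under neutral, alcohol-free conditions chosen so that the acid-labile benzylic 4-hydroxyl of the lower unit is neither solvolysed nor reduced, and no stereocentre is touched.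

**Compound list**

1 | pyrogallol | Oc1cccc(O)c1O | starting material
2 | 2,2-diphenyl-1,3-benzodioxol-4-ol | Oc1cccc2OC(c3ccccc3)(c3ccccc3)Oc12 | intermediate
3 | 5-bromo-2,2-diphenyl-1,3-benzodioxol-4-ol | Oc1c(Br)ccc2OC(c3ccccc3)(c3ccccc3)Oc12 | intermediate
4 | potassium vinyltrifluoroborate | C=C[B-](F)(F)F.[K+] | starting material
5 | 2,2-diphenyl-5-vinyl-1,3-benzodioxol-4-ol | Oc1c(C=C)ccc2OC(c3ccccc3)(c3ccccc3)Oc12 | intermediate
6 | 1-(benzyloxy)-4-bromobenzene | Brc1ccc(OCc2ccccc2)cc1 | starting material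
7 | dibenzyl oxalate | O=C(OCc1ccccc1)C(=O)OCc1ccccc1 | starting material
8 | [4-(benzyloxy)phenyl]magnesium bromide | Br[Mg]c1ccc(OCc2ccccc2)cc1 | intermediate
9 | benzyl 2-[4-(benzyloxy)phenyl]-2-oxoacetate | O=C(OCc1ccccc1)C(=O)c1ccc(OCc2ccccc2)cc1 | intermediate
10 | benzyl (2S)-2-[4-(benzyloxy)phenyl]-2-hydroxyacetate | O[C@@H](c1ccc(OCc2ccccc2)cc1)C(=O)OCc1ccccc1 | intermediate
11 | benzyl (2R)-2-[4-(benzyloxy)phenyl]-2-[(2,2-diphenyl-5-vinyl-1,3-benzodioxol-4-yl)oxy]acetate | c1ccccc1COc1ccc(cc1)[C@@H](Oc1c(C=C)ccc2OC(c3ccccc3)(c3ccccc3)Oc12)C(=O)OCc1ccccc1 | intermediate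
12 | (2R)-3-(benzyloxy)-2-[4-(benzyloxy)phenyl]-7,8-(diphenylmethylenedioxy)-2H-chromene | c1ccccc1COc1ccc(cc1)[C@H]1Oc2c(ccc3OC(c4ccccc4)(c4ccccc4)Oc32)C=C1OCc1ccccc1 | intermediate
13 | C4β borane adduct of 12 (boron trans to the 3-benzyloxy group, 2,3-cis) | c1ccccc1COc1ccc(cc1)[C@H]1Oc2c(ccc3OC(c4ccccc4)(c4ccccc4)Oc32)[C@H](B)[C@H]1OCc1ccccc1 | intermediate
14 | (2R,3R,4S)-3-(benzyloxy)-2-[4-(benzyloxy)phenyl]-7,8-(diphenylmethylenedioxy)chroman-4-ol (2,3-cis-3,4-trans) | c1ccccc1COc1ccc(cc1)[C@H]1Oc2c(ccc3OC(c4ccccc4)(c4ccccc4)Oc32)[C@H](O)[C@H]1OCc1ccccc1 | intermediate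
15 | 5-bromo-7-{(2R,3R)-3-(benzyloxy)-2-[4-(benzyloxy)phenyl]-7,8-(diphenylmethylenedioxy)chroman-4β-yl}-2,2-diphenyl-1,3-benzodioxol-4-ol (aryl at C4 trans to the 3-benzyloxy group) | c1ccccc1COc1ccc(cc1)[C@H]1Oc2c(ccc3OC(c4ccccc4)(c4ccccc4)Oc32)[C@H](c2cc(Br)c(O)c3OC(c4ccccc4)(c4ccccc4)Oc23)[C@H]1OCc1ccccc1 | intermediate
16 | 5-vinyl analogue of 15 | c1ccccc1COc1ccc(cc1)[C@H]1Oc2c(ccc3OC(c4ccccc4)(c4ccccc4)Oc32)[C@H](c2cc(C=C)c(O)c3OC(c4ccccc4)(c4ccccc4)Oc23)[C@H]1OCc1ccccc1 | intermediate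
17 | 1,2-bis(benzyloxy)-4-bromobenzene | Brc1ccc(OCc2ccccc2)c(OCc2ccccc2)c1 | starting material
18 | [3,4-bis(benzyloxy)phenyl]magnesium bromide | Br[Mg]c1ccc(OCc2ccccc2)c(OCc2ccccc2)c1 | intermediate
19 | benzyl 2-[3,4-bis(benzyloxy)phenyl]-2-oxoacetate | O=C(OCc1ccccc1)C(=O)c1ccc(OCc2ccccc2)c(OCc2ccccc2)c1 | intermediate
20 | benzyl (2S)-2-[3,4-bis(benzyloxy)phenyl]-2-hydroxyacetate | O[C@@H](c1ccc(OCc2ccccc2)c(OCc2ccccc2)c1)C(=O)OCc1ccccc1 | intermediate
21 | benzyl (2R)-2-[3,4-bis(benzyloxy)phenyl]-2-(aryloxy)acetate, the aryloxy group being phenol 16 | c1ccccc1COc1ccc(cc1)[C@H]1Oc2c(ccc3OC(c4ccccc4)(c4ccccc4)Oc32)[C@H](c2cc(C=C)c(c4OC(c5ccccc5)(c5ccccc5)Oc24)O[C@H](c2ccc(OCc4ccccc4)c(OCc4ccccc4)c2)C(=O)OCc2ccccc2)[C@H]1OCc1ccccc1 | intermediate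
22 | lower unit (2R)-3-benzyloxy-2-[3,4-bis(benzyloxy)phenyl]-7,8-(diphenylmethylenedioxy)-2H-chromene carrying at C6 the protected upper flavan-4β-yl unit | c1ccccc1COc1ccc(cc1)[C@H]1Oc2c(ccc3OC(c4ccccc4)(c4ccccc4)Oc32)[C@H](c2cc3c(c4OC(c5ccccc5)(c5ccccc5)Oc24)O[C@H](c2ccc(OCc4ccccc4)c(OCc4ccccc4)c2)C(OCc2ccccc2)=C3)[C@H]1OCc1ccccc1 | intermediate
23 | lower-unit C4β borane adduct of 22 (boron trans to the 3-benzyloxy group, 2,3-cis) | c1ccccc1COc1ccc(cc1)[C@H]1Oc2c(ccc3OC(c4ccccc4)(c4ccccc4)Oc32)[C@H](c2cc3c(c4OC(c5ccccc5)(c5ccccc5)Oc24)O[C@H](c2ccc(OCc4ccccc4)c(OCc4ccccc4)c2)[C@H](OCc2ccccc2)[C@H]3B)[C@H]1OCc1ccccc1 | intermediate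
24 | fully protected target: lower unit (2R,3R,4S)-3-benzyloxy-chroman-4-ol (2,3-cis-3,4-trans), upper unit as in 15 | c1ccccc1COc1ccc(cc1)[C@H]1Oc2c(ccc3OC(c4ccccc4)(c4ccccc4)Oc32)[C@H](c2cc3c(c4OC(c5ccccc5)(c5ccccc5)Oc24)O[C@H](c2ccc(OCc4ccccc4)c(OCc4ccccc4)c2)[C@H](OCc2ccccc2)[C@H]3O)[C@H]1OCc1ccccc1 | intermediate
25 | (2R,3R,4S)-2-(3,4-dihydroxyphenyl)-6-[(2R,3R,4S)-3,7,8-trihydroxy-2-(4-hydroxyphenyl)chroman-4-yl]chroman-3,4,7,8-tetrol (CNP0275688.1) | Oc1ccc([C@H]2Oc3c(ccc(O)c3O)[C@H](c3cc4c(c(O)c3O)O[C@H](c3ccc(O)c(O)c3)[C@H](O)[C@H]4O)[C@H]2O)cc1 | target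

**Step count.** 16 steps in total. The longest linear sequence is 12 steps (1, 2, 3, 6, 7, 8, 9, 10, 13, 14, 15, 16, from pyrogallol); steps 4–5 and 11–12 are two-step side branches.

**The three steps most likely to fail**

Step 14. The titanium carbene may be used up after the methylenation stage, so that the material stops at the open-chain enol ether, or the large, strongly coordinating substrate may decompose the reagent before the ring closes. Fallback: from 21, Petasis methylenation with Cp2TiMe2 (toluene, 70 °C, dark) would give the acyclic benzyl enol ether F1, which is isolated on base-washed silica and closed by ring-closing metathesis with the second-generation Hoveyda–Grubbs catalyst RuCl2(H2IMes)(=CH-C6H4-2-OiPr) in toluene at 80 °C. This forms the same C3=C4 bond and returns to 22.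

Step 15. Boron may attach at C3 instead of C4, because the electron-rich ring A also stabilises positive charge at C4 in the transition state, or the trans β-benzyloxy borane may eliminate before oxidation. Fallback: from 22, epoxidation with dimethyldioxirane (acetone/CH2Cl2, −40 °C) on the face opposite the C2 aryl group, then hydrolysis of the epoxy ether on wet silica, would give the lower-unit 4β-hydroxy-3-ketone F2. Hydroxyl-directed reduction with Me4NBH(OAc)3 (MeCN/AcOH, −30 °C), with hydride delivered from the 4β-OH face (also the face away from the C2 aryl group), would give the 2,3-cis-3,4-trans diol F3 with a free lower 3-hydroxyl. F3 is hydrogenolysed under the conditions of step 16 and the route is rejoined at 25.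

Step 16. The benzylic C4–OH bond of the lower unit may be hydrogenolysed, or it may ionise on the catalyst once the 7-hydroxyl is free and lead to self-condensation. Fallback: from 24, Dess–Martin oxidation (NaHCO3, CH2Cl2, 0 °C) would give the lower-unit 4-ketone F4. Hydrogenolysis (H2, Pd(OH)2/C, THF/EtOAc) would then free all hydroxyls to give the polyphenolic 2,3-cis-3-hydroxyflavan-4-one dimer F5, the deactivated aryl ketone being inert. Reduction with Me4NBH(OAc)3 (MeCN/AcOH, −20 °C), with hydride delivered from the axial 3-hydroxyl, would set the 4β-hydroxyl and give 25.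

**Further compounds**

F1 | step 14 | acyclic benzyl enol ether: the (1R)-1-[3,4-bis(benzyloxy)phenyl]-2-(benzyloxy)prop-2-en-1-yl ether of phenol 16 | c1ccccc1COc1ccc(cc1)[C@H]1Oc2c(ccc3OC(c4ccccc4)(c4ccccc4)Oc32)[C@H](c2cc(C=C)c(c4OC(c5ccccc5)(c5ccccc5)Oc24)O[C@H](c2ccc(OCc4ccccc4)c(OCc4ccccc4)c2)C(=C)OCc2ccccc2)[C@H]1OCc1ccccc1
F2 | step 15 | protected dimer whose lower unit is the (2R,4S)-4β-hydroxy-flavan-3-one | c1ccccc1COc1ccc(cc1)[C@H]1Oc2c(ccc3OC(c4ccccc4)(c4ccccc4)Oc32)[C@H](c2cc3c(c4OC(c5ccccc5)(c5ccccc5)Oc24)O[C@H](c2ccc(OCc4ccccc4)c(OCc4ccccc4)c2)C(=O)[C@H]3O)[C@H]1OCc1ccccc1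
F3 | step 15 | protected dimer with free lower (2R,3R,4S)-3,4-diol (2,3-cis-3,4-trans) | c1ccccc1COc1ccc(cc1)[C@H]1Oc2c(ccc3OC(c4ccccc4)(c4ccccc4)Oc32)[C@H](c2cc3c(c4OC(c5ccccc5)(c5ccccc5)Oc24)O[C@H](c2ccc(OCc4ccccc4)c(OCc4ccccc4)c2)[C@H](O)[C@H]3O)[C@H]1OCc1ccccc1
F4 | step 16 | protected dimer whose lower unit is the 2,3-cis-3-benzyloxy-flavan-4-one | c1ccccc1COc1ccc(cc1)[C@H]1Oc2c(ccc3OC(c4ccccc4)(c4ccccc4)Oc32)[C@H](c2cc3c(c4OC(c5ccccc5)(c5ccccc5)Oc24)O[C@H](c2ccc(OCc4ccccc4)c(OCc4ccccc4)c2)[C@H](OCc2ccccc2)C3=O)[C@H]1OCc1ccccc1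
F5 | step 16 | free polyphenolic dimer whose lower unit is the 2,3-cis-3-hydroxyflavan-4-one | Oc1ccc([C@H]2Oc3c(ccc(O)c3O)[C@H](c3cc4c(c(O)c3O)O[C@H](c3ccc(O)c(O)c3)[C@H](O)C4=O)[C@H]2O)cc1
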